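## Retrosynthetic overview

- The target comes from anti-E2 dehydration of a tertiary cyclohexanol that already carries the CHBr–CH2Cl arm. That arm comes from alkoxide-directed bromochlorination of a 2-vinyl carbinol (the new step), and the carbinol from vinyl addition to (1R,5S)-5-bromo-4,4-dimethyl-2-oxocyclohexyl acetate.
- The only ring is closed once, by bromonium-initiated cyclisation of an acyclic enol acetate. The C–Br centre is relayed from the acetoxy centre through a chair.
- Key disconnection: the C–O bond of the acetoxy-bearing carbon. It is made first, by L-proline-catalysed α-aminoxylation of sulcatone, and it is the stereochemical origin of the route.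
- Order of events: C–O stereocentre, then ring with C–Br, then quaternary carbinol, then CHBr–CH2Cl, then ring alkene.

Assumption: L-proline gives the (R)-aminoxy ketone, and the (S)-ligand in step 5 gives (1′R); if either sense is reversed, the mirror-image catalyst is used.

Convention: numbers cover substrates, intermediates and products; atom-donating reagents are given by name and SMILES in each step. (S)-L is the tridentate Schiff base of 3,5-di-tert-butylsalicylaldehyde and (S)-2-amino-3,3-dimethyl-1,1-diphenylbutan-1-ol.

## Route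

Step 1
Reactants: 1 6-methylhept-5-en-2-one (sulcatone)
Product: 3 (R)-3-hydroxy-6-methylhept-5-en-2-one, via anilinooxy ketone 2 (not isolated)
Conditions: 1 (3 equiv), PhNO (1 equiv, slow addition), L-proline (20 mol%), DMSO, rt; then CuSO4·5H2O (0.3 equiv), MeOH, 0 °C
Reagents that add atoms: nitrosobenzene, O=Nc1ccccc1
Why: Proline-catalysed α-aminoxylation (enamine O-nitroso aldol): the anti enamine on the methylene side attacks the nitroso oxygen that is hydrogen-bonded to the carboxylic acid (Houk–List model), which sets C3 as R, and the copper-mediated N–O cleavage that follows does not touch the new stereocentre.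

Step 2
Reactants: 3 (R)-3-hydroxy-6-methylhept-5-en-2-one
Product: 5 (R)-6-methylhepta-1,5-diene-2,3-diyl diacetate, via dilithium alkoxide-enolate 4 (not isolated)
Conditions: LDA (2.2 equiv), THF, −78 °C; Ac2O (3 equiv), −78 to 0 °C
Reagents that add atoms: acetic anhydride, CC(=O)OC(C)=O
Why: Kinetic enolisation and O-acylation: the lithium alkoxide formed first shields its own α-hydrogen, so the second equivalent of LDA removes a methyl proton, and acetic anhydride traps both oxygens to give the terminal enol acetate with C3 intact.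

Step 3
Reactants: 5 (R)-6-methylhepta-1,5-diene-2,3-diyl diacetate
Product: 6 (1R,5S)-5-bromo-4,4-dimethyl-2-oxocyclohexyl acetate
Conditions: NBS (1.05 equiv), HFIP, 0 °C; aq. NaHCO3
Reagents that add atoms: N-bromosuccinimide, O=C1CCC(=O)N1Br
Why: Bromonium-initiated cation–olefin cyclisation (6-endo) with an enol acetate as terminating nucleophile, a terminator established in acid-induced terpenoid cyclisations: Br+ goes to the more electron-rich trisubstituted alkene, the enol carbon attacks the tertiary terminus anti to bromine through a chair with OAc and Br both equatorial, which sets C5 as S (cis to the acetate), and loss of the enol acetyl group unveils the ketone.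

Step 4
Reactants: 6 (1R,5S)-5-bromo-4,4-dimethyl-2-oxocyclohexyl acetate
Product: 7 (1R,2R,5S)-5-bromo-2-ethenyl-2-hydroxy-4,4-dimethylcyclohexyl acetate
Conditions: CH2=CHMgBr (1.3 equiv), THF, −78 °C; aq. NH4Cl
Reagents that add atoms: vinylmagnesium bromide, C=C[Mg]Br
Why: Grignard 1,2-addition to the α-acyloxy ketone, which is far faster than attack on the ester at −78 °C: the axial methyl on C4 blocks the axial trajectory, so vinyl enters equatorially and the new tertiary hydroxyl (C2, R) is axial and cis to the acetate.

Step 5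
Reactants: 7 (1R,2R,5S)-5-bromo-2-ethenyl-2-hydroxy-4,4-dimethylcyclohexyl acetate
Product: 8 (1R,2S,5S)-5-bromo-2-[(1R)-1-bromo-2-chloroethyl]-2-hydroxy-4,4-dimethylcyclohexyl acetate
Conditions: NBS (1.1 equiv), ClTi(OiPr)3 (1.2 equiv), (S)-L (20 mol%), hexanes/CH2Cl2, −20 °C
Reagents that add atoms: N-bromosuccinimide, O=C1CCC(=O)N1Br; chlorotitanium triisopropoxide, CC(C)O[Ti](Cl)(OC(C)C)OC(C)C
Why: Proposed new method: titanium/Schiff-base-catalysed bromochlorination, shown so far for primary allylic alcohols, is extended to a tertiary vinyl carbinol; the tertiary alkoxide exchanges onto ligand-bound ClTi(OiPr)3, NBS forms the bromonium on the vinyl face left open by the ligand, and the titanium-bound chloride is delivered through a six-membered array to the terminal carbon (also the unhindered, inductively favoured site), which gives anti addition with Br internal and Cl terminal and sets C1′ as R; closest known reaction type: Burns-type catalytic enantioselective bromochlorination of allylic alcohols with NBS, ClTi(OiPr)3 and a chiral Schiff base.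

Step 6
Reactants: 8 (1R,2S,5S)-5-bromo-2-[(1R)-1-bromo-2-chloroethyl]-2-hydroxy-4,4-dimethylcyclohexyl acetate
Product: 10 (1R,5S)-5-bromo-2-[(1R)-1-bromo-2-chloroethyl]-4,4-dimethylcyclohex-2-en-1-yl acetate (CNP0213819.1), via tertiary chlorosulfite 9 (not isolated)
Conditions: SOCl2 (1.5 equiv), pyridine (5 equiv), CH2Cl2, −20 to 0 °C
Reagents that add atoms: none
Why: Dehydration by anti E2 elimination of the tertiary chlorosulfite: with the C2 oxygen axial the antiperiplanar hydrogens sit on C3 and C1, and the electron-rich C3–H is lost in preference to the C–H bonds geminal to OAc or Br, which gives the C2=C3 alkene without touching C1, C5 or C1′.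

## Compound list

1 | 6-methylhept-5-en-2-one (sulcatone) | CC(=O)CCC=C(C)C | starting material
2 | (R)-3-(anilinooxy)-6-methylhept-5-en-2-one | CC(=O)[C@H](ONc1ccccc1)CC=C(C)C | intermediate (not isolated)
3 | (R)-3-hydroxy-6-methylhept-5-en-2-one | CC(=O)[C@H](O)CC=C(C)C | intermediate
4 | dilithium (R)-6-methylhepta-1,5-diene-2,3-bis(olate) | [Li+].[Li+].C=C([O-])[C@H]([O-])CC=C(C)C | intermediate (not isolated)
5 | (R)-6-methylhepta-1,5-diene-2,3-diyl diacetate | C=C(OC(C)=O)[C@H](OC(C)=O)CC=C(C)C | intermediate
6 | (1R,5S)-5-bromo-4,4-dimethyl-2-oxocyclohexyl acetate | CC(=O)O[C@@H]1C[C@H](Br)C(C)(C)CC1=O | intermediate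
7 | (1R,2R,5S)-5-bromo-2-ethenyl-2-hydroxy-4,4-dimethylcyclohexyl acetate | CC(=O)O[C@@H]1C[C@H](Br)C(C)(C)C[C@@]1(O)C=C | intermediate
8 | (1R,2S,5S)-5-bromo-2-[(1R)-1-bromo-2-chloroethyl]-2-hydroxy-4,4-dimethylcyclohexyl acetate | CC(=O)O[C@@H]1C[C@H](Br)C(C)(C)C[C@@]1(O)[C@@H](Br)CCl | intermediate
9 | (1R,2S,5S)-5-bromo-2-[(1R)-1-bromo-2-chloroethyl]-2-[(chlorosulfinyl)oxy]-4,4-dimethylcyclohexyl acetate | CC(=O)O[C@@H]1C[C@H](Br)C(C)(C)C[C@@]1(OS(Cl)=O)[C@@H](Br)CCl | intermediate (not isolated)
10 | (1R,5S)-5-bromo-2-[(1R)-1-bromo-2-chloroethyl]-4,4-dimethylcyclohex-2-en-1-yl acetate | CC(=O)O[C@@H]1C[C@H](Br)C(C)(C)C=C1[C@@H](Br)CCl | target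

## Step count and risks

Total step count: 6. Longest linear sequence: 6 (fully linear from sulcatone).

Three steps most likely to fail:

**Step 3 (bromocyclisation).** The enol acetate may be brominated directly, the C1 acetate may take part in bromonium opening, and a chair with axial OAc would give the trans isomer. Fallback, setting out from 3 and coming back at 7: vinylmagnesium bromide (2.5 equiv) adds to ketol 3 to give (3RS,4R)-3,7-dimethylocta-1,6-diene-3,4-diol F1. Ac2O/pyridine acetylates only the secondary hydroxyl, giving (3RS,4R)-3-hydroxy-3,7-dimethylocta-1,6-dien-4-yl acetate F2. Methyl N-(triethylammoniosulfonyl)carbamate (Burgess reagent) dehydrates the tertiary alcohol toward the methyl group, giving the myrcene-type triene (4R)-7-methyl-3-methylideneocta-1,6-dien-4-yl acetate F3. NBS in HFIP/H2O then cyclises F3 with the diene as terminator, and water captures the allyl cation at its tertiary end on the face of the neighbouring acetate, which gives 7.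

**Step 5 (the proposed new step).** A tertiary alkoxide may exchange onto titanium too slowly, leaving an undirected and unselective background reaction, or semipinacol ring expansion may compete. Fallback by known reactions only, setting out from 7 and coming back at 8: hydroxyl-directed epoxidation with VO(acac)2 (cat.)/t-BuOOH gives (1R,5S)-5-bromo-2-hydroxy-4,4-dimethyl-2-[(2R)-oxiran-2-yl]cyclohexyl acetate F4, with its epimer removed by chromatography. Li2CuCl4 opens the oxirane at its CH2 to give the chloro diol (1R,5S)-5-bromo-2-[(1S)-2-chloro-1-hydroxyethyl]-2-hydroxy-4,4-dimethylcyclohexyl acetate F5. SOCl2/Et3N gives the spiro cyclic sulfite of this diol F6, and RuCl3 (cat.)/NaIO4 gives the spiro cyclic sulfate F7. LiBr opens F7 at the secondary carbon with inversion, and dilute H2SO4 hydrolyses the remaining tertiary sulfate ester to give 8.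

**Step 6 (dehydration).** Elimination could go toward C1′ (vinyl bromide) or C1 (enol acetate), and the neighbouring bromine could take part in ionisation. Fallback, setting out from 6 and coming back at 10, which never makes a tertiary alcohol: Tf2O with 2,6-di-tert-butyl-4-methylpyridine converts ketone 6 into the enol triflate (1R,5S)-5-bromo-4,4-dimethyl-2-(trifluoromethanesulfonyloxy)cyclohex-2-en-1-yl acetate F8, enolising away from the acetoxy carbon. Nozaki–Hiyama–Kishi coupling with chloroacetaldehyde (NiCl2 cat., CrCl2, DMF) gives the allylic chlorohydrin (1R,5S)-5-bromo-2-[(1S)-2-chloro-1-hydroxyethyl]-4,4-dimethylcyclohex-2-en-1-yl acetate F9 after separation from its C1′ epimer. CBr4/PPh3 (Appel, inversion; the SN2′ terminus is neopentyl) gives 10.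

## Further compounds

F1 | step 3 | (3RS,4R)-3,7-dimethylocta-1,6-diene-3,4-diol | C=CC(C)(O)[C@H](O)CC=C(C)C
F2 | step 3 | (3RS,4R)-3-hydroxy-3,7-dimethylocta-1,6-dien-4-yl acetate | C=CC(C)(O)[C@H](OC(C)=O)CC=C(C)C
F3 | step 3 | (4R)-7-methyl-3-methylideneocta-1,6-dien-4-yl acetate | C=CC(=C)[C@H](OC(C)=O)CC=C(C)C
F4 | step 5 | (1R,5S)-5-bromo-2-hydroxy-4,4-dimethyl-2-[(2R)-oxiran-2-yl]cyclohexyl acetate (ring OH cis to OAc) | CC(=O)O[C@@H]1C[C@H](Br)C(C)(C)C[C@@]1(O)[C@H]2CO2
F5 | step 5 | (1R,5S)-5-bromo-2-[(1S)-2-chloro-1-hydroxyethyl]-2-hydroxy-4,4-dimethylcyclohexyl acetate (ring OH cis to OAc) | CC(=O)O[C@@H]1C[C@H](Br)C(C)(C)C[C@@]1(O)[C@H](O)CCl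
F6 | step 5 | spiro cyclic sulfite (1,3,2-dioxathiolane 2-oxide) of diol F5 (configuration as in F5; sulfur epimers) | CC(=O)O[C@@H]1C[C@H](Br)C(C)(C)C[C@]12OS(=O)O[C@@H]2CCl
F7 | step 5 | spiro cyclic sulfate (1,3,2-dioxathiolane 2,2-dioxide) of diol F5 (configuration as in F5) | CC(=O)O[C@@H]1C[C@H](Br)C(C)(C)C[C@]12OS(=O)(=O)O[C@@H]2CCl
F8 | step 6 | (1R,5S)-5-bromo-4,4-dimethyl-2-(trifluoromethanesulfonyloxy)cyclohex-2-en-1-yl acetate | CC(=O)O[C@@H]1C[C@H](Br)C(C)(C)C=C1OS(=O)(=O)C(F)(F)F
F9 | step 6 | (1R,5S)-5-bromo-2-[(1S)-2-chloro-1-hydroxyethyl]-4,4-dimethylcyclohex-2-en-1-yl acetate | CC(=O)O[C@@H]1C[C@H](Br)C(C)(C)C=C1[C@H](O)CCl
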